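Ring B (on C3; ring atoms C1'–C6', C1' bonded to C3) is made last. Three of its bonds (C1'–C2', C2'–C3', C5'–C6') form when terminal alkyne 11 and the methoxy(1-methoxyvinyl)carbene complex 16 of zerovalent chromium combine in a Dötz benzannulation. The step exploits the oxygen pattern of ring B: O on C2' and O on C5' are para, as the CO-derived phenol carbon and the carbene carbon always are, O on C4' comes from the vinyl ether carbon, and C1' stems from the substituted alkyne carbon. Precursor 11 is the silyl ether of an alkynol that already holds C1 (R) and C3 (S), both set on a trans-3,5-disubstituted butyrolactone.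

Key step: step 8

Remark: chain atoms are numbered as in butan-1-ol (C1 carbinol with ring A, C3 methine with ring B); lactol 8 is carried as a mixture of anomers; in 17 the Cr(CO)3 fragment is η6-bound to ring B and is written as a separate fragment in the SMILES.

Step 1
Reactants: 1 1,2,4-trimethoxybenzene; 2 succinic anhydride
Product: 3 4-oxo-4-(2,4,5-trimethoxyphenyl)butanoic acid
Conditions: AlCl3, CH2Cl2, 0 °C to rt; aq. HCl
Reagents that add atoms: none
Why: Friedel–Crafts acylation should occur only at C5 of 1, the position para to the 2-methoxy and ortho to the 4-methoxy group, and the low temperature limits AlCl3 cleavage of the methoxy group ortho to the new ketone.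

Step 2
Reactants: 3 4-oxo-4-(2,4,5-trimethoxyphenyl)butanoic acid
Product: 5 (5R)-5-(2,4,5-trimethoxyphenyl)oxolan-2-one, via hydroxy acid 4 (not isolated)
Conditions: RuCl[(R,R)-TsDPEN](p-cymene) (cat.), HCO2H/Et3N (5:2), 40 °C
Reagents that add atoms: none
Why: Noyori-type asymmetric transfer hydrogenation of the aryl ketone, in which the (R,R) ligand should deliver hydride to the face that gives the R carbinol (the sense known for aryl alkyl ketones), followed by lactonization of the γ-hydroxy acid in the weakly acidic formate medium.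

Step 3
Reactants: 5 (5R)-5-(2,4,5-trimethoxyphenyl)oxolan-2-one
Product: 7 (3S,5R)-3-methyl-5-(2,4,5-trimethoxyphenyl)oxolan-2-one, via lithium enolate 6 (not isolated)
Conditions: LiN(SiMe3)2, THF, −78 °C; MeI, −78 °C
Reagents that add atoms: iodomethane, CI
Why: Kinetic alkylation of the lactone enolate, in which iodomethane should approach the face opposite the C5 aryl group and so set C3 as S (trans), while the low temperature suppresses proton exchange that would cause double methylation or drift towards the cis isomer.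

Step 4
Reactants: 7 (3S,5R)-3-methyl-5-(2,4,5-trimethoxyphenyl)oxolan-2-one
Product: 8 (3S,5R)-3-methyl-5-(2,4,5-trimethoxyphenyl)oxolan-2-ol (anomeric mixture)
Conditions: i-Bu2AlH, CH2Cl2, −78 °C; aq. potassium sodium tartrate
Reagents that add atoms: none
Why: Partial hydride reduction of a lactone stops at the aluminium hemiacetal at −78 °C and gives the lactol on hydrolysis, and C3 is not touched because no enolization is involved.

Step 5
Reactants: 8 (3S,5R)-3-methyl-5-(2,4,5-trimethoxyphenyl)oxolan-2-ol
Product: 10 (1R,3S)-3-methyl-1-(2,4,5-trimethoxyphenyl)pent-4-yn-1-ol, via hydroxy aldehyde 9 (not isolated)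
Conditions: dimethyl (1-diazo-2-oxopropyl)phosphonate, K2CO3, MeOH, 0 °C to rt
Reagents that add atoms: dimethyl (1-diazo-2-oxopropyl)phosphonate (Ohira–Bestmann reagent), CC(=O)C(=[N+]=[N-])P(=O)(OC)OC
Why: Ohira–Bestmann variant of the Seyferth–Gilbert homologation, in which the lactol opens to aldehyde 9, the diazophosphonate anion olefinates it, and loss of N2 with a 1,2-hydrogen shift gives the terminal alkyne; mild carbonate at low temperature should keep C3 from epimerizing.

Step 6
Reactants: 10 (1R,3S)-3-methyl-1-(2,4,5-trimethoxyphenyl)pent-4-yn-1-ol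
Product: 11 tert-butyldimethyl{[(1R,3S)-3-methyl-1-(2,4,5-trimethoxyphenyl)pent-4-yn-1-yl]oxy}silane
Conditions: TBSCl, imidazole, DMF, rt
Reagents that add atoms: tert-butyldimethylsilyl chloride, CC(C)(C)[Si](C)(C)Cl
Why: Imidazole-promoted silylation of a secondary alcohol under non-acidic conditions leaves the ionizable, electron-rich benzylic C–O bond intact and masks the hydroxyl that could otherwise trap the ketene in step 8.

Step 7
Reactants: 12 methyl vinyl ether; 13 Cr(CO)6 (chromium hexacarbonyl)
Product: 16 pentacarbonyl[methoxy(1-methoxyvinyl)carbene]chromium, via 1-methoxyvinyllithium 14 (not isolated), via lithium acylchromate 15 (not isolated)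
Conditions: t-BuLi, THF, −78 to 0 °C; Cr(CO)6, THF, −78 °C to rt; Me3OBF4, CH2Cl2, 0 °C
Reagents that add atoms: trimethyloxonium tetrafluoroborate, C[O+](C)C.F[B-](F)(F)F
Why: Fischer carbene synthesis, in which α-lithiation of the enol ether gives 14, its addition to a CO ligand gives acylchromate 15, and O-methylation by the oxonium salt gives the alkoxycarbene.

Step 8
Reactants: 11 tert-butyldimethyl{[(1R,3S)-3-methyl-1-(2,4,5-trimethoxyphenyl)pent-4-yn-1-yl]oxy}silane; 16 pentacarbonyl[methoxy(1-methoxyvinyl)carbene]chromium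
Product: 18 2-[(2S,4R)-4-(tert-butyldimethylsilyloxy)-4-(2,4,5-trimethoxyphenyl)butan-2-yl]-4,5-dimethoxyphenol, via arene Cr(CO)3 complex 17 (not isolated)
Conditions: 16 (1.5 equiv), degassed THF, 50 °C, Ar; then air, Et2O, rt
Reagents that add atoms: none
Why: Dötz benzannulation: thermal loss of one CO from 16 lets the alkyne of 11 insert into the Cr=C bond to give a vinylcarbene, CO insertion gives a chromium-bound dienylketene, and a 6π-electrocyclization followed by tautomerization gives the Cr(CO)3-bound 4-methoxyphenol 17, from which air releases 18. The closest known reaction type is the benzannulation of alkenyl methoxycarbene chromium complexes, including α-alkoxyvinyl ones such as the dihydropyranyl complex, with terminal alkynes to give 4-methoxyphenols. Ring B closes by formation of the C2'–C3' bond in the electrocyclization, after C5'–C6' (alkyne insertion) and C1'–C2' (CO insertion) have been made, a formal [3+2+1] assembly. No stereocenter is created, and C1 and C3 are spectators, the propargylic C3 not being acidic under these neutral conditions. The step needs regioselective alkyne insertion, which the terminal alkyne secures because its unsubstituted carbon bonds to the carbene carbon and the branched carbon ends next to the CO-derived phenol carbon. It also needs the ketene to escape interception, which the silyl ether on C1 secures by blocking closure of a six-membered lactone.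

Step 9
Reactants: 18 2-[(2S,4R)-4-(tert-butyldimethylsilyloxy)-4-(2,4,5-trimethoxyphenyl)butan-2-yl]-4,5-dimethoxyphenol
Product: 19 tert-butyldimethyl{[(1R,3S)-1,3-bis(2,4,5-trimethoxyphenyl)butyl]oxy}silane
Conditions: MeI, K2CO3, acetone, 56 °C, Ar
Reagents that add atoms: iodomethane, CI
Why: Williamson ether synthesis on the phenoxide, the only acidic site, under conditions that leave the silyl ether and both stereocenters untouched.

Step 10
Reactants: 19 tert-butyldimethyl{[(1R,3S)-1,3-bis(2,4,5-trimethoxyphenyl)butyl]oxy}silane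
Product: 20 (1R,3S)-1,3-bis(2,4,5-trimethoxyphenyl)butan-1-ol
Conditions: Bu4NF, THF, 0 °C to rt; water
Reagents that add atoms: none
Why: Fluoride-driven cleavage of the Si–O bond under non-acidic conditions should free the C1 alcohol without ionizing the electron-rich benzylic position, so the R configuration is kept.

Compound list
1 | 1,2,4-trimethoxybenzene | COc1ccc(OC)c(OC)c1 | starting material
2 | succinic anhydride | O=C1CCC(=O)O1 | starting material
3 | 4-oxo-4-(2,4,5-trimethoxyphenyl)butanoic acid | COc1cc(OC)c(C(=O)CCC(=O)O)cc1OC | intermediate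
4 | (4R)-4-hydroxy-4-(2,4,5-trimethoxyphenyl)butanoic acid | COc1cc(OC)c([C@H](O)CCC(=O)O)cc1OC | intermediate
5 | (5R)-5-(2,4,5-trimethoxyphenyl)oxolan-2-one | COc1cc(OC)c([C@H]2CCC(=O)O2)cc1OC | intermediate
6 | lithium enolate of 5, lithium (5R)-5-(2,4,5-trimethoxyphenyl)-4,5-dihydrofuran-2-olate | COc1cc(OC)c([C@H]2CC=C(O[Li])O2)cc1OC | intermediate
7 | (3S,5R)-3-methyl-5-(2,4,5-trimethoxyphenyl)oxolan-2-one (trans) | COc1cc(OC)c([C@H]2C[C@H](C)C(=O)O2)cc1OC | intermediate
8 | (3S,5R)-3-methyl-5-(2,4,5-trimethoxyphenyl)oxolan-2-ol, anomeric mixture | COc1cc(OC)c([C@H]2C[C@H](C)C(O)O2)cc1OC | intermediate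
9 | (2S,4R)-4-hydroxy-2-methyl-4-(2,4,5-trimethoxyphenyl)butanal | COc1cc(OC)c([C@H](O)C[C@H](C)C=O)cc1OC | intermediate
10 | (1R,3S)-3-methyl-1-(2,4,5-trimethoxyphenyl)pent-4-yn-1-ol | COc1cc(OC)c([C@H](O)C[C@H](C)C#C)cc1OC | intermediate
11 | tert-butyldimethyl{[(1R,3S)-3-methyl-1-(2,4,5-trimethoxyphenyl)pent-4-yn-1-yl]oxy}silane, that is (3S,5R)-5-(tert-butyldimethylsilyloxy)-3-methyl-5-(2,4,5-trimethoxyphenyl)pent-1-yne | COc1cc(OC)c([C@H](O[Si](C)(C)C(C)(C)C)C[C@H](C)C#C)cc1OC | intermediate
12 | methyl vinyl ether | C=COC | starting material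
13 | Cr(CO)6, chromium hexacarbonyl | O=C=[Cr](=C=O)(=C=O)(=C=O)(=C=O)=C=O | starting material
14 | 1-methoxyvinyllithium | [Li]C(=C)OC | intermediate
15 | lithium pentacarbonyl(2-methoxyacryloyl)chromate | [Li+].[O-]C(C(=C)OC)=[Cr](=C=O)(=C=O)(=C=O)(=C=O)=C=O | intermediate
16 | pentacarbonyl[methoxy(1-methoxyvinyl)carbene]chromium | COC(C(=C)OC)=[Cr](=C=O)(=C=O)(=C=O)(=C=O)=C=O | intermediate
17 | Cr(CO)3 complex of phenol 18, η6 on ring B | COc1cc(OC)c([C@H](O[Si](C)(C)C(C)(C)C)C[C@H](C)c2cc(OC)c(OC)cc2O)cc1OC.O=C=[Cr](=C=O)=C=O | intermediate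
18 | 2-[(2S,4R)-4-(tert-butyldimethylsilyloxy)-4-(2,4,5-trimethoxyphenyl)butan-2-yl]-4,5-dimethoxyphenol | COc1cc(OC)c([C@H](O[Si](C)(C)C(C)(C)C)C[C@H](C)c2cc(OC)c(OC)cc2O)cc1OC | intermediate
19 | tert-butyldimethyl{[(1R,3S)-1,3-bis(2,4,5-trimethoxyphenyl)butyl]oxy}silane | COc1cc(OC)c([C@H](O[Si](C)(C)C(C)(C)C)C[C@H](C)c2cc(OC)c(OC)cc2OC)cc1OC | intermediate
20 | (1R,3S)-1,3-bis(2,4,5-trimethoxyphenyl)butan-1-ol | COc1cc(OC)c([C@H](O)C[C@H](C)c2cc(OC)c(OC)cc2OC)cc1OC | target

Total step count: 10. Longest linear sequence: 9 steps (steps 1 to 6, then 8, 9 and 10); step 7 is a one-step side branch.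

Steps most likely to fail

Step 8. After alkyne insertion the vinylcarbene or ketene may be diverted into cyclobutenone, furan or five-membered-ring products, or complex 16 may decay thermally before it inserts. The fallback sets out from 1 and comes back at 20; it brings ring B in intact instead of building it. Friedel–Crafts acylation of 1 with (E)-but-2-enoyl chloride (AlCl3, CH2Cl2, −20 °C) should give (E)-1-(2,4,5-trimethoxyphenyl)but-2-en-1-one F1. Hayashi–Miyaura conjugate addition of 2,4,5-trimethoxyphenylboronic acid ([Rh(acac)(C2H4)2], (R)-BINAP, dioxane/H2O, 100 °C) should then give (S)-1,3-bis(2,4,5-trimethoxyphenyl)butan-1-one F2. The ligand antipode is chosen by analogy with acyclic (E)-enones and would be confirmed on the first run. Reduction of F2 with the (S)-methyl oxazaborolidine (CBS catalyst) and BH3·SMe2 at −20 °C, which places hydride on the face that gives the R carbinol, should lead directly to 20.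

Step 5. C3 may epimerize through enolization of the open aldehyde under carbonate in methanol, and slow opening of the lactol would prolong that exposure. The fallback sets out from 7 and comes back at 11; it uses an open-chain, already silylated aldehyde and a non-basic olefination.
- Opening of 7 with MeNH(OMe)·HCl and i-PrMgCl (THF, −20 °C) should give (2S,4R)-4-hydroxy-N-methoxy-N,2-dimethyl-4-(2,4,5-trimethoxyphenyl)butanamide F3.
- Prompt silylation (TBSCl, imidazole, DMF) should give (2S,4R)-4-(tert-butyldimethylsilyloxy)-N-methoxy-N,2-dimethyl-4-(2,4,5-trimethoxyphenyl)butanamide F4.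
- Reduction with i-Bu2AlH (THF, −78 °C) should give (2S,4R)-4-(tert-butyldimethylsilyloxy)-2-methyl-4-(2,4,5-trimethoxyphenyl)butanal F5.
- Corey–Fuchs olefination (CBr4, PPh3, Et3N, CH2Cl2, 0 °C) should give tert-butyl{[(1R,3S)-5,5-dibromo-3-methyl-1-(2,4,5-trimethoxyphenyl)pent-4-en-1-yl]oxy}dimethylsilane F6.
- n-BuLi (2 equiv, THF, −78 °C) should give lithium (3S,5R)-5-(tert-butyldimethylsilyloxy)-3-methyl-5-(2,4,5-trimethoxyphenyl)pent-1-yn-1-ide F7, which water converts into 11.

Step 3. Facial selectivity in the enolate methylation may be poor, and proton exchange may cause double methylation or equilibration towards the cis lactone. The fallback sets out from 1 and comes back at 7; it sets C3 by catalyst control before the carbinol is made. Friedel–Crafts acylation of 1 with itaconic anhydride (AlCl3, CH2Cl2, 0 °C), at the carbonyl remote from the methylidene group, should give 2-methylidene-4-oxo-4-(2,4,5-trimethoxyphenyl)butanoic acid F8. Asymmetric hydrogenation of this itaconate-type acid (H2, [Rh(cod)(Et-DuPhos)]BF4, MeOH; the ligand antipode is fixed in a first run so that the S acid results) should give (2S)-2-methyl-4-oxo-4-(2,4,5-trimethoxyphenyl)butanoic acid F9. Transfer hydrogenation under the conditions of step 2 should give (2S,4R)-4-hydroxy-2-methyl-4-(2,4,5-trimethoxyphenyl)butanoic acid F10, which lactonizes in the same flask to 7.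

Further compounds
F1 | step 8 | (E)-1-(2,4,5-trimethoxyphenyl)but-2-en-1-one | COc1cc(OC)c(C(=O)/C=C/C)cc1OC
F2 | step 8 | (3S)-1,3-bis(2,4,5-trimethoxyphenyl)butan-1-one | COc1cc(OC)c(C(=O)C[C@H](C)c2cc(OC)c(OC)cc2OC)cc1OC
F3 | step 5 | (2S,4R)-4-hydroxy-N-methoxy-N,2-dimethyl-4-(2,4,5-trimethoxyphenyl)butanamide | COc1cc(OC)c([C@H](O)C[C@H](C)C(=O)N(C)OC)cc1OC
F4 | step 5 | (2S,4R)-4-(tert-butyldimethylsilyloxy)-N-methoxy-N,2-dimethyl-4-(2,4,5-trimethoxyphenyl)butanamide | COc1cc(OC)c([C@H](O[Si](C)(C)C(C)(C)C)C[C@H](C)C(=O)N(C)OC)cc1OC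
F5 | step 5 | (2S,4R)-4-(tert-butyldimethylsilyloxy)-2-methyl-4-(2,4,5-trimethoxyphenyl)butanal | COc1cc(OC)c([C@H](O[Si](C)(C)C(C)(C)C)C[C@H](C)C=O)cc1OC
F6 | step 5 | tert-butyl{[(1R,3S)-5,5-dibromo-3-methyl-1-(2,4,5-trimethoxyphenyl)pent-4-en-1-yl]oxy}dimethylsilane | COc1cc(OC)c([C@H](O[Si](C)(C)C(C)(C)C)C[C@H](C)C=C(Br)Br)cc1OC
F7 | step 5 | lithium (3S,5R)-5-(tert-butyldimethylsilyloxy)-3-methyl-5-(2,4,5-trimethoxyphenyl)pent-1-yn-1-ide | COc1cc(OC)c([C@H](O[Si](C)(C)C(C)(C)C)C[C@H](C)C#C[Li])cc1OC
F8 | step 3 | 2-methylidene-4-oxo-4-(2,4,5-trimethoxyphenyl)butanoic acid | COc1cc(OC)c(C(=O)CC(=C)C(=O)O)cc1OC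
F9 | step 3 | (2S)-2-methyl-4-oxo-4-(2,4,5-trimethoxyphenyl)butanoic acid | COc1cc(OC)c(C(=O)C[C@H](C)C(=O)O)cc1OC
F10 | step 3 | (2S,4R)-4-hydroxy-2-methyl-4-(2,4,5-trimethoxyphenyl)butanoic acid | COc1cc(OC)c([C@H](O)C[C@H](C)C(=O)O)cc1OC
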